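**Plan**
- Feature: in the oxolane (O1; C2 with 3,4-dimethoxyphenyl; C3 and C4 with the cis methyls; C5 with 3,4,5-trimethoxyphenyl) the two methyls can be read as the reduced arms of a γ-lactone fused across C3–C4. This gives a cis-fused 3,7-dioxabicyclo[3.3.0]octan-8-one with the C2 aryl endo and the C5 aryl exo.
- Retrosynthesis: both methyls are returned to the lactone, then the ring bond C2–C3 is cut (carbene C–H insertion), then the diazo group, the O1–C2 benzyl ether bond and last the C4–C5 aldol bond.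
- Forward: an Evans syn-aldol joins C4–C5, O-benzylation installs O1–C2, and the pentenoyl chain is reshaped into the γ-lactone (first ring). Diazo transfer and Rh2(OAc)4-catalysed 1,5 C–H insertion close the oxolane (second ring), and the lactone is then cut down to the two methyls.
- Stereochemistry: C4 and C5 come from the (S)-4-benzyloxazolidinone syn-aldol (syn in the chain becomes 4,5-trans in the ring), C3 from the obligatory cis ring fusion, and C2 from endo-selective insertion.

Key step: step 9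

Remark: the bicyclic lactone is numbered as 3,7-dioxabicyclo[3.3.0]octan-8-one (C1 α to the carbonyl C8, aryl-bearing C2 and C4, C5 the second fusion carbon); "endo" means on the concave face, and bicyclic C1, C2, C4, C5 correspond to C3, C2, C5, C4 of the target oxolane.

**Route**

Step 1
Reactants: 1 pent-4-enoic acid; 2 (4S)-4-benzyl-1,3-oxazolidin-2-one
Product: 4 (4S)-4-benzyl-3-(pent-4-enoyl)-1,3-oxazolidin-2-one, via pent-4-enoic pivalic anhydride 3 (not isolated)
Conditions: t-BuCOCl, Et3N, THF, −20 °C; then LiCl, 2, −20 °C to rt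
Reagents that add atoms: none
Why: N-acylation of the oxazolidinone through the mixed pivalic anhydride (LiCl-assisted acyl transfer) is a standard preparation of Evans imides and attacks the less hindered pentenoyl carbonyl of 3, leaving the alkene and the auxiliary stereocentre untouched.

Step 2
Reactants: 4 (4S)-4-benzyl-3-(pent-4-enoyl)-1,3-oxazolidin-2-one; 5 3,4,5-trimethoxybenzaldehyde
Product: 8 (4S)-4-benzyl-3-{(2S)-2-[(S)-hydroxy(3,4,5-trimethoxyphenyl)methyl]pent-4-enoyl}-1,3-oxazolidin-2-one, via dibutylboron Z-enolate 6 (not isolated), via dibutylboron aldolate 7 (not isolated)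
Conditions: n-Bu2BOTf (1.1 equiv), i-Pr2NEt (1.3 equiv), CH2Cl2, 0 °C; 5, −78 to 0 °C; then pH 7 buffer, MeOH, 30% H2O2, 0 °C
Reagents that add atoms: none
Why: Evans syn-aldol reaction, in which the Z-boron enolate 6 adds to the aldehyde through a chair Zimmerman–Traxler transition state on the enolate face remote from the benzyl group, so that both new stereocentres (C2 S, carbinol S, syn) are set by the auxiliary.

Step 3
Reactants: 9 (3,4-dimethoxyphenyl)methanol
Product: 10 3,4-dimethoxybenzyl 2,2,2-trichloroacetimidate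
Conditions: Cl3CCN (1.5 equiv), DBU (0.1 equiv), CH2Cl2, 0 °C
Reagents that add atoms: trichloroacetonitrile, N#CC(Cl)(Cl)Cl
Why: DBU-catalysed addition of the benzylic alcohol to trichloroacetonitrile is the routine preparation of benzyl trichloroacetimidates and creates no stereocentre.

Step 4
Reactants: 8 (4S)-4-benzyl-3-{(2S)-2-[(S)-hydroxy(3,4,5-trimethoxyphenyl)methyl]pent-4-enoyl}-1,3-oxazolidin-2-one; 10 3,4-dimethoxybenzyl 2,2,2-trichloroacetimidate
Product: 11 (4S)-4-benzyl-3-{(2S)-2-[(S)-[(3,4-dimethoxyphenyl)methoxy](3,4,5-trimethoxyphenyl)methyl]pent-4-enoyl}-1,3-oxazolidin-2-one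
Conditions: 10 (2 equiv), camphorsulfonic acid (0.1 equiv), CH2Cl2, 0 °C to rt
Reagents that add atoms: none
Why: Acid-catalysed O-benzylation with a trichloroacetimidate (imidate etherification) alkylates the secondary alcohol through the stabilised 3,4-dimethoxybenzyl cation under conditions that avoid the retro-aldol cleavage a basic Williamson alkylation would provoke, and it touches no stereocentre.

Step 5
Reactants: 11 (4S)-4-benzyl-3-{(2S)-2-[(S)-[(3,4-dimethoxyphenyl)methoxy](3,4,5-trimethoxyphenyl)methyl]pent-4-enoyl}-1,3-oxazolidin-2-one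
Product: 12 (2R)-2-[(S)-[(3,4-dimethoxyphenyl)methoxy](3,4,5-trimethoxyphenyl)methyl]pent-4-en-1-ol
Conditions: LiBH4 (2 equiv), MeOH (2 equiv), THF, 0 °C
Reagents that add atoms: none
Why: Reductive cleavage of the Evans imide with LiBH4 in the presence of methanol attacks the exocyclic carbonyl and gives the primary alcohol without epimerising the α-centre, whose descriptor changes from S to R only through the priority rules.

Step 6
Reactants: 12 (2R)-2-[(S)-[(3,4-dimethoxyphenyl)methoxy](3,4,5-trimethoxyphenyl)methyl]pent-4-en-1-ol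
Product: 14 (4R)-4-[(S)-[(3,4-dimethoxyphenyl)methoxy](3,4,5-trimethoxyphenyl)methyl]oxolan-2-ol (both anomers), via open-chain hydroxy aldehyde 13 (not isolated)
Conditions: OsO4 (2 mol %), NaIO4 (4 equiv), 2,6-lutidine (2 equiv), 1,4-dioxane/H2O 3:1, rt
Reagents that add atoms: osmium tetroxide, O=[Os](=O)(=O)=O (carries the new oxygen; regenerated by sodium periodate, [Na+].[O-]I(=O)(=O)=O)
Why: Lemieux–Johnson oxidation cleaves the terminal alkene selectively in the presence of the electron-rich arenes that ozone could attack, and the γ-hydroxy aldehyde 13 closes spontaneously to the five-membered lactol, whose anomeric centre is erased in the next step.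

Step 7
Reactants: 14 (4R)-4-[(S)-[(3,4-dimethoxyphenyl)methoxy](3,4,5-trimethoxyphenyl)methyl]oxolan-2-ol
Product: 15 (4R)-4-[(S)-[(3,4-dimethoxyphenyl)methoxy](3,4,5-trimethoxyphenyl)methyl]oxolan-2-one
Conditions: Pr4N[RuO4] (5 mol %), N-methylmorpholine N-oxide (2 equiv), 4 Å molecular sieves, CH2Cl2, rt
Reagents that add atoms: none
Why: Ley–Griffith oxidation turns lactols into lactones under neutral conditions that leave the oxidation-prone 3,4-dimethoxybenzyl ether and both stereocentres intact.

Step 8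
Reactants: 15 (4R)-4-[(S)-[(3,4-dimethoxyphenyl)methoxy](3,4,5-trimethoxyphenyl)methyl]oxolan-2-one
Product: 17 (4R)-3-diazo-4-[(S)-[(3,4-dimethoxyphenyl)methoxy](3,4,5-trimethoxyphenyl)methyl]oxolan-2-one, via 3-trifluoroacetyl lactone 16 (not isolated)
Conditions: LiN(SiMe3)2 (1.1 equiv), THF, −78 °C; CF3CO2CH2CF3 (1.3 equiv); aq HCl work-up; then 4-AcNHC6H4SO2N3 (1.5 equiv), Et3N (1.5 equiv), H2O (1 equiv), MeCN, rt
Reagents that add atoms: 4-acetamidobenzenesulfonyl azide, CC(=O)Nc1ccc(cc1)S(=O)(=O)N=[N+]=[N-]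
Why: Danheiser detrifluoroacetylative diazo transfer, in which Claisen trifluoroacetylation of the lactone enolate makes C3 acidic enough for Regitz-type diazo transfer from the sulfonyl azide and the trifluoroacetyl group then leaves as the N-sulfonyl trifluoroacetamide, while neither existing stereocentre is enolisable.

Step 9
Reactants: 17 (4R)-3-diazo-4-[(S)-[(3,4-dimethoxyphenyl)methoxy](3,4,5-trimethoxyphenyl)methyl]oxolan-2-one
Product: 18 (1R,2S,4S,5R)-2-(3,4-dimethoxyphenyl)-4-(3,4,5-trimethoxyphenyl)-3,7-dioxabicyclo[3.3.0]octan-8-one (2-aryl endo, 4-aryl exo)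
Conditions: Rh2(OAc)4 (2 mol %), CH2Cl2, reflux, 17 added slowly by syringe pump at high dilution
Reagents that add atoms: none
Why: Rh2(OAc)4 takes up the diazo carbon with loss of N2 to give an electrophilic dirhodium carbene at the lactone α-carbon (future C1), which inserts into one benzylic C–H bond of the OCH2Ar group in a concerted, three-centre, hydride-transfer-like step that forms the C1–C2 bond. The closest known reaction type is the Rh2(OAc)4-catalysed 1,5 C–H insertion of α-diazo-γ-butyrolactones into benzylic ether C–H bonds, which gives cis-fused dioxabicyclo[3.3.0]octanones with the new aryl endo. The oxolane ring (C1, C2, O3, C4, C5) closes by 1,5-insertion, that is, five-membered ring formation by C–C bond making between the carbene carbon and the ether α-carbon. C1 is fixed by the tether, since a carbene held in the lactone can reach the C–H bond only on the face that carries the side chain at C5, so the ring fusion must be cis; C2 is fixed by which diastereotopic benzylic hydrogen reacts, and the aryl is expected to point over the lactone (endo), away from the carboxylate wall of the dirhodium core that lies on the exo side of C1. The step needs 1,5-insertion to outrun 1,2-hydride shift to the butenolide and attack on the trimethoxyphenyl ring: the target C–H bond is doubly activated (ether oxygen and electron-rich aryl) and sits at the ideal distance for a five-membered ring, slow addition suppresses carbene dimerisation, and the syn-aldol-derived carbinol centre keeps its aryl on the convex face at C4.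

Step 10
Reactants: 18 (1R,2S,4S,5R)-2-(3,4-dimethoxyphenyl)-4-(3,4,5-trimethoxyphenyl)-3,7-dioxabicyclo[3.3.0]octan-8-one
Product: 19 [(2S,3S,4R,5S)-2-(3,4-dimethoxyphenyl)-5-(3,4,5-trimethoxyphenyl)oxolane-3,4-diyl]dimethanol
Conditions: LiAlH4 (2 equiv), THF, 0 °C; then H2O, 15% aq NaOH, H2O
Reagents that add atoms: none
Why: LiAlH4 reduction of a lactone to the 1,4-diol is routine, proceeds faster than enolisation at C1, and so carries the cis ring fusion over into the two cis hydroxymethyl groups.

Step 11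
Reactants: 19 [(2S,3S,4R,5S)-2-(3,4-dimethoxyphenyl)-5-(3,4,5-trimethoxyphenyl)oxolane-3,4-diyl]dimethanol
Product: 20 [(2S,3S,4R,5S)-2-(3,4-dimethoxyphenyl)-5-(3,4,5-trimethoxyphenyl)oxolane-3,4-diyl]bis(methylene) dimethanesulfonate
Conditions: MsCl (3 equiv), Et3N (4 equiv), CH2Cl2, −20 to 0 °C
Reagents that add atoms: methanesulfonyl chloride, CS(=O)(=O)Cl
Why: Sulfonylation of both primary alcohols with MsCl/Et3N (through sulfene) is fast at low temperature, and excess reagent should make the second mesylation outrun cyclisation of the mono-mesylate to a bicyclic ether.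

Step 12
Reactants: 20 [(2S,3S,4R,5S)-2-(3,4-dimethoxyphenyl)-5-(3,4,5-trimethoxyphenyl)oxolane-3,4-diyl]bis(methylene) dimethanesulfonate
Product: 21 ligraminol A, (2S,3R,4S,5S)-2-(3,4-dimethoxyphenyl)-3,4-dimethyl-5-(3,4,5-trimethoxyphenyl)oxolane
Conditions: LiBHEt3 (6 equiv), THF, 0 °C to rt
Reagents that add atoms: none
Why: LiBHEt3 (Super-Hydride) reduces primary sulfonates by SN2 hydride displacement at carbon, so both CH2OMs arms should become the cis methyl groups without touching the ring C–O bonds or any stereocentre.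

**Compound list**

1 | pent-4-enoic acid | C=CCCC(=O)O | starting material
2 | (4S)-4-benzyl-1,3-oxazolidin-2-one | O=C1N[C@@H](Cc2ccccc2)CO1 | starting material
3 | pent-4-enoic pivalic anhydride | C=CCCC(=O)OC(=O)C(C)(C)C | intermediate
4 | (4S)-4-benzyl-3-(pent-4-enoyl)-1,3-oxazolidin-2-one | C=CCCC(=O)N1[C@@H](Cc2ccccc2)COC1=O | intermediate
5 | 3,4,5-trimethoxybenzaldehyde | COc1cc(C=O)cc(OC)c1OC | starting material
6 | (4S)-4-benzyl-3-[(1Z)-1-[(dibutylboranyl)oxy]penta-1,4-dien-1-yl]-1,3-oxazolidin-2-one (dibutylboron Z-enolate) | C=CC/C=C(\OB(CCCC)CCCC)N1[C@@H](Cc2ccccc2)COC1=O | intermediate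
7 | (4S)-4-benzyl-3-{(2S)-2-[(S)-[(dibutylboranyl)oxy](3,4,5-trimethoxyphenyl)methyl]pent-4-enoyl}-1,3-oxazolidin-2-one (dibutylboron aldolate) | C=CC[C@@H]([C@H](OB(CCCC)CCCC)c1cc(OC)c(OC)c(OC)c1)C(=O)N1[C@@H](Cc2ccccc2)COC1=O | intermediate
8 | (4S)-4-benzyl-3-{(2S)-2-[(S)-hydroxy(3,4,5-trimethoxyphenyl)methyl]pent-4-enoyl}-1,3-oxazolidin-2-one | C=CC[C@@H]([C@H](O)c1cc(OC)c(OC)c(OC)c1)C(=O)N1[C@@H](Cc2ccccc2)COC1=O | intermediate
9 | (3,4-dimethoxyphenyl)methanol | COc1ccc(CO)cc1OC | starting material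
10 | 3,4-dimethoxybenzyl 2,2,2-trichloroacetimidate | COc1ccc(COC(=N)C(Cl)(Cl)Cl)cc1OC | intermediate
11 | (4S)-4-benzyl-3-{(2S)-2-[(S)-[(3,4-dimethoxyphenyl)methoxy](3,4,5-trimethoxyphenyl)methyl]pent-4-enoyl}-1,3-oxazolidin-2-one | C=CC[C@@H]([C@H](OCc1ccc(OC)c(OC)c1)c2cc(OC)c(OC)c(OC)c2)C(=O)N3[C@@H](Cc4ccccc4)COC3=O | intermediate
12 | (2R)-2-[(S)-[(3,4-dimethoxyphenyl)methoxy](3,4,5-trimethoxyphenyl)methyl]pent-4-en-1-ol | C=CC[C@H](CO)[C@H](OCc1ccc(OC)c(OC)c1)c2cc(OC)c(OC)c(OC)c2 | intermediate
13 | (3R,4S)-4-[(3,4-dimethoxyphenyl)methoxy]-3-(hydroxymethyl)-4-(3,4,5-trimethoxyphenyl)butanal | O=CC[C@H](CO)[C@H](OCc1ccc(OC)c(OC)c1)c2cc(OC)c(OC)c(OC)c2 | intermediate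
14 | (4R)-4-[(S)-[(3,4-dimethoxyphenyl)methoxy](3,4,5-trimethoxyphenyl)methyl]oxolan-2-ol (both anomers) | OC1C[C@H](CO1)[C@H](OCc2ccc(OC)c(OC)c2)c3cc(OC)c(OC)c(OC)c3 | intermediate
15 | (4R)-4-[(S)-[(3,4-dimethoxyphenyl)methoxy](3,4,5-trimethoxyphenyl)methyl]oxolan-2-one | O=C1C[C@H](CO1)[C@H](OCc2ccc(OC)c(OC)c2)c3cc(OC)c(OC)c(OC)c3 | intermediate
16 | (4R)-4-[(S)-[(3,4-dimethoxyphenyl)methoxy](3,4,5-trimethoxyphenyl)methyl]-3-(trifluoroacetyl)oxolan-2-one (C3 epimers and enol) | O=C1OC[C@H]([C@H](OCc2ccc(OC)c(OC)c2)c3cc(OC)c(OC)c(OC)c3)C1C(=O)C(F)(F)F | intermediate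
17 | (4R)-3-diazo-4-[(S)-[(3,4-dimethoxyphenyl)methoxy](3,4,5-trimethoxyphenyl)methyl]oxolan-2-one | COc1ccc(CO[C@H](c2cc(OC)c(OC)c(OC)c2)[C@H]3COC(=O)C3=[N+]=[N-])cc1OC | intermediate
18 | (1R,2S,4S,5R)-2-(3,4-dimethoxyphenyl)-4-(3,4,5-trimethoxyphenyl)-3,7-dioxabicyclo[3.3.0]octan-8-one (2-aryl endo, 4-aryl exo) | O1[C@H](c3ccc(OC)c(OC)c3)[C@@H]2C(=O)OC[C@@H]2[C@H]1c4cc(OC)c(OC)c(OC)c4 | intermediate
19 | [(2S,3S,4R,5S)-2-(3,4-dimethoxyphenyl)-5-(3,4,5-trimethoxyphenyl)oxolane-3,4-diyl]dimethanol | COc1ccc([C@H]2O[C@H](c3cc(OC)c(OC)c(OC)c3)[C@@H](CO)[C@H]2CO)cc1OC | intermediate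
20 | [(2S,3S,4R,5S)-2-(3,4-dimethoxyphenyl)-5-(3,4,5-trimethoxyphenyl)oxolane-3,4-diyl]bis(methylene) dimethanesulfonate | COc1ccc([C@H]2O[C@H](c3cc(OC)c(OC)c(OC)c3)[C@@H](COS(C)(=O)=O)[C@H]2COS(C)(=O)=O)cc1OC | intermediate
21 | ligraminol A, (2S,3R,4S,5S)-2-(3,4-dimethoxyphenyl)-3,4-dimethyl-5-(3,4,5-trimethoxyphenyl)oxolane | COc1ccc([C@H]2O[C@H](c3cc(OC)c(OC)c(OC)c3)[C@@H](C)[C@H]2C)cc1OC | target

**Step count and risks**

Total step count: 12. Longest linear sequence: 11 steps (steps 1, 2 and 4 to 12, from pent-4-enoic acid); step 3 is a one-step side branch.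

Steps most likely to fail:

Step 9. The carbene may be diverted into 1,2-hydride migration from the neighbouring ring carbon (butenolide formation) or into electrophilic attack on an ortho carbon of the trimethoxyphenyl ring, or the insertion may show too little endo preference at C2. The fallback sets out from 15 and comes back at 18; it makes the same C1–C2 bond by enolate acylation and sets C2 by hydride delivery instead of by carbene insertion. The lithium enolate of 15 (LiN(SiMe3)2, 2 equiv, THF, −78 °C) would be C-acylated with 3,4-dimethoxybenzoyl chloride in a crossed Claisen condensation to give the β-keto lactone (4R)-3-(3,4-dimethoxybenzoyl)-4-[(S)-[(3,4-dimethoxyphenyl)methoxy](3,4,5-trimethoxyphenyl)methyl]oxolan-2-one F1. Oxidative removal of the 3,4-dimethoxybenzyl ether with DDQ (CH2Cl2/pH 7 buffer) should free the carbinol, which closes onto the ketone to give the cis-fused hemiketal (1R,4S,5R)-2-(3,4-dimethoxyphenyl)-2-hydroxy-4-(3,4,5-trimethoxyphenyl)-3,7-dioxabicyclo[3.3.0]octan-8-one F2. Et3SiH/BF3·OEt2 (CH2Cl2, −78 °C) would then reduce the derived oxocarbenium ion with hydride arriving on the convex face, which leaves the aryl endo and gives 18.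

Step 4. The acid needed to activate the imidate may ionise the electron-rich benzylic carbinol (loss of configuration or elimination), or the hindered secondary alcohol may react more slowly than the imidate rearranges or alkylates itself. The fallback sets out from 8 and comes back at 12; it delivers the benzyl group intramolecularly from an acetal. LiBH4 (THF, MeOH, 0 °C) would reduce 8 to the diol (1S,2R)-2-(prop-2-en-1-yl)-1-(3,4,5-trimethoxyphenyl)propane-1,3-diol F3. Acetal exchange with 3,4-dimethoxybenzaldehyde dimethyl acetal (pyridinium p-toluenesulfonate, CH2Cl2) should give the thermodynamic acetal (2S,4S,5R)-2-(3,4-dimethoxyphenyl)-5-(prop-2-en-1-yl)-4-(3,4,5-trimethoxyphenyl)-1,3-dioxane F4. Reductive opening with i-Bu2AlH (CH2Cl2, −78 to 0 °C), in which aluminium binds the less hindered primary oxygen, would leave the 3,4-dimethoxybenzyl group on the secondary oxygen and give 12.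

Step 12. Hydride may attack sulfur and release an alkoxide that displaces the neighbouring mesylate (closure to a 3,7-dioxabicyclo[3.3.0]octane), or displacement at the β-branched carbons may be sluggish. The fallback sets out from 20 and comes back at 21; it replaces ionic hydride displacement by radical dehalogenation. Finkelstein exchange (NaI, butanone, reflux) would give (2S,3R,4S,5S)-2-(3,4-dimethoxyphenyl)-3,4-bis(iodomethyl)-5-(3,4,5-trimethoxyphenyl)oxolane F5, and Bu3SnH with azobisisobutyronitrile (toluene, 80 °C) would remove both iodines to give 21.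

Further compounds
F1 | step 9 | (4R)-3-(3,4-dimethoxybenzoyl)-4-[(S)-[(3,4-dimethoxyphenyl)methoxy](3,4,5-trimethoxyphenyl)methyl]oxolan-2-one (C3 epimers) | O=C1OC[C@H]([C@H](OCc2ccc(OC)c(OC)c2)c3cc(OC)c(OC)c(OC)c3)C1C(=O)c4ccc(OC)c(OC)c4
F2 | step 9 | (1R,4S,5R)-2-(3,4-dimethoxyphenyl)-2-hydroxy-4-(3,4,5-trimethoxyphenyl)-3,7-dioxabicyclo[3.3.0]octan-8-one (hemiketal, C2 open) | O1C(O)(c3ccc(OC)c(OC)c3)[C@@H]2C(=O)OC[C@@H]2[C@H]1c4cc(OC)c(OC)c(OC)c4
F3 | step 4 | (1S,2R)-2-(prop-2-en-1-yl)-1-(3,4,5-trimethoxyphenyl)propane-1,3-diol | C=CC[C@H](CO)[C@H](O)c1cc(OC)c(OC)c(OC)c1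
F4 | step 4 | (2S,4S,5R)-2-(3,4-dimethoxyphenyl)-5-(prop-2-en-1-yl)-4-(3,4,5-trimethoxyphenyl)-1,3-dioxane | C=CC[C@@H]1CO[C@H](c2ccc(OC)c(OC)c2)O[C@@H]1c3cc(OC)c(OC)c(OC)c3
F5 | step 12 | (2S,3R,4S,5S)-2-(3,4-dimethoxyphenyl)-3,4-bis(iodomethyl)-5-(3,4,5-trimethoxyphenyl)oxolane | COc1ccc([C@H]2O[C@H](c3cc(OC)c(OC)c(OC)c3)[C@@H](CI)[C@H]2CI)cc1OC
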